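**Plan**

1. Numbering: seven-membered ring C1 (tertiary carbinol carrying the acyl chain C2–C4), C5 (ester carbinol), C6 (lactone O–CH), C7, C8 (CH2), C9 (CHOH), C10 (CHMe); lactone C11 (α-carbon), C12 (C=O), C13 (=CH2).
2. Enabling feature: the oxygens on C5 and C9 are 1,5-related through C6–C7–C8, and C6/C7 carry a cis-fused five-membered oxygen ring. This is the pattern left by an enone–enol ether [2+2] photocycloaddition followed by retro-aldol opening, so the ring maps onto a cyclopentane-1,3-dione enol ether (C9, C8, C5, C1, C10) and 2,3-dihydrofuran (O, C6, C7, C11, C12).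
3. Retrosynthetic cuts, in order: C11=C13 (Mannich methylenation), the C5–O ester bond, C1–C2 (acetylide added to a C1 ketone, the alkyne later hydrated at C2), the C12 carbonyl oxygen (ether oxidation), then C5–C6 and C7–C8 together with re-formation of C5–C8.
4. Forward: the benzyl enol ether of the dione is methylated (C10); irradiation with dihydrofuran builds the cyclobutane, and hydrogenolysis lets it open to the seven-membered 1,4-diketone; the tetrahydrofuran becomes the lactone; the C5 carbonyl is transposed to C1; the side chain is added; C5 is acylated; ketone, methylene and free hydroxyls are unveiled last.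
5. Stereochemistry: C6/C7 cis from the cyclic alkene and C10 from the facial bias of the photocycloaddition; absolute configuration by separation of diastereomeric (2R,3R)-butane-2,3-diol ketals; C1 by Felkin–Anh addition to the C1 ketone; C5 and C9 by hydride delivery from the C1 hydroxyl; C4 and the ester centre from (S)-but-3-yn-2-ol and (2S)-2-methylbutanoic anhydride.

Key step: step 3

Remark: α denotes the ring face of the C6–O and C7–C11 bonds, β the face of H6 and H7; compounds 4 and 6–9 are racemic and are drawn as the enantiomer that is carried on.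

**Route**

Step 1
Reactants: 1 cyclopentane-1,3-dione; 2 benzyl alcohol
Product: 3 3-(benzyloxy)cyclopent-2-en-1-one
Conditions: p-TsOH·H2O (cat.), toluene, reflux, Dean–Stark trap
Reagents that add atoms: none
Why: Acid-catalysed condensation of the enolised symmetric 1,3-dione with the alcohol (vinylogous Fischer esterification) with azeotropic removal of water should give a single enol ether; no stereocentre is formed.

Step 2
Reactants: 3 3-(benzyloxy)cyclopent-2-en-1-one
Product: 4 (±)-3-(benzyloxy)-5-methylcyclopent-2-en-1-one
Conditions: LiN(iPr)2, THF, −78 °C; MeI, −78 → −30 °C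
Reagents that add atoms: iodomethane, CI
Why: Stork–Danheiser kinetic deprotonation of the vinylogous ester at the α′-carbon (the future C10) and SN2 methylation should place the methyl next to the ketone, which fixes which carbonyl becomes C9; the new centre is racemic.

Step 3
Reactants: 4 (±)-3-(benzyloxy)-5-methylcyclopent-2-en-1-one; 5 2,3-dihydrofuran
Product: 8 (±)-cis-fused tetrahydrofuran–cycloheptane-1,4-dione (C5 and C9 ketones; 10α-methyl), via head-to-tail photoadduct 6 (not isolated), via cyclobutanol 7 (not isolated)
Conditions: hν (Hg lamp, Pyrex, λ > 290 nm), 5 (10 equiv), EtOAc, −20 °C; excess 5 evaporated; then H2 (1 atm), Pd(OH)2 on carbon, EtOAc, rt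
Reagents that add atoms: none
Why: Excitation and intersystem crossing give the triplet enone, which adds to the electron-rich double bond of 5 through a 1,4-diradical, the oxygen-bearing C6 bonding to the β-carbon C5 and C7 to the α-carbon C8 (head-to-tail); the closest known reaction type is the De Mayo reaction of enol derivatives of 1,3-diketones. The cyclobutane closes by recombination of that diradical after spin inversion (intermolecular [2+2]); the seven-membered ring is not closed by bond formation but appears when hydrogenolysis of the benzyl ether of 6 frees cyclobutanol 7, whose strain-driven retro-aldol cleaves the C5–C8 bond shared by the four- and five-membered rings. C6 and C7 become cis because both new bonds must form on one face of the five-membered alkene, a trans-fused oxabicyclo[3.2.0]heptane being prohibitively strained. The C10 methyl of racemic 4 should steer 5 to the opposite face of the enone and, with the usual exo orientation of the incoming ring, end on the α face; any C10 epimer is removed by chromatography. The step needs head-to-tail regiochemistry, which the polarisation of the excited enone towards enol ethers favours, and the neutral hydrogenolysis keeps the base-labile C6 and C10 centres intact.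

Step 4
Reactants: 8 (±)-cis-fused tetrahydrofuran–cycloheptane-1,4-dione
Product: 9 (±)-diketo lactone (6,12-olide; C5 and C9 ketones; 10α-methyl)
Conditions: RuCl3·xH2O (cat.), NaIO4, CCl4/MeCN/H2O, rt
Reagents that add atoms: sodium periodate, [Na+].[O-]I(=O)(=O)=O
Why: Catalytically generated RuO4 should oxidise the ether α-methylene C12 to the lactone carbonyl, because the other α-position, C6–H, is tertiary, hindered and deactivated by the adjacent C5 carbonyl; no stereocentre changes.

Step 5
Reactants: 9 (±)-diketo lactone; 10 (2R,3R)-butane-2,3-diol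
Product: 11 C9 (2R,3R)-butane-2,3-diyl ketal of (3aS,6R,8aR)-9 (C5 ketone; 6,12-olide; 10α-methyl)
Conditions: 10 (3 equiv), HC(OEt)3, p-TsOH·H2O (cat.), CH2Cl2, rt; chromatographic separation of the two diastereomeric ketals
Reagents that add atoms: none
Why: Acid-catalysed ketalisation should occur at C9 only, since the C5 carbonyl is flanked by the acyloxy-bearing C6 and forms an oxocarbenium ion far less readily; the enantiopure diol turns the racemate into two diastereomers, so their separation is a classical resolution in which at most half of the material can be the wanted ketal 11.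

Step 6
Reactants: 11 C9 ketal keto lactone
Product: 12 C5 triethylsilyl enol ether (C1=C5) of 11
Conditions: LiN(iPr)2, Et3SiCl (present before the base), THF, −78 °C
Reagents that add atoms: chlorotriethylsilane, CC[Si](Cl)(CC)CC
Why: Kinetic deprotonation by the hindered amide should take place at the unhindered C1 methylene rather than at the tertiary C6–H or the less acidic lactone α-CH2, and immediate O-silylation (silyl enol ether formation with internal quench) forestalls acyl transfer from the lactone.

Step 7
Reactants: 12 C5 triethylsilyl enol ether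
Product: 14 1β-hydroxy-5α-(triethylsilyloxy) ketal lactone, via C1 alkylborane 13 (not isolated)
Conditions: BH3·THF, THF, 0 °C; then NaBO3·4H2O, H2O, rt
Reagents that add atoms: sodium perborate, [Na+].[Na+].O[B-]1(O)OO[B-](O)(O)OO1
Why: Hydroboration–oxidation of the silyl enol ether places boron on C1 (the carbon β to oxygen) and hydrogen on C5 by syn addition from the β face, the α face being blocked by the C10 methyl next to C1 and the lactone oxygen on C6 next to C5; oxidation with retention then gives the 1β-alcohol and the 5α-silyl ether (a 1,2-carbonyl transposition).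

Step 8
Reactants: 14 1β-hydroxy-5α-(triethylsilyloxy) ketal lactone
Product: 15 C1 ketone (5α-triethylsilyloxy; C9 ketal)
Conditions: Dess–Martin periodinane, NaHCO3, CH2Cl2, 0 °C → rt
Reagents that add atoms: none
Why: Dess–Martin oxidation of the secondary alcohol under buffered, non-enolising conditions should give the C1 ketone without epimerising C5 or C10.

Step 9
Reactants: 16 (S)-but-3-yn-2-ol
Product: 17 (S)-3-(triisopropylsilyloxy)but-1-yne
Conditions: iPr3SiCl, imidazole, DMF, rt
Reagents that add atoms: chlorotriisopropylsilane, CC(C)[Si](Cl)(C(C)C)C(C)C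
Why: Standard silylation of the secondary propargylic alcohol; the stereocentre (the future C4) comes from the chiral pool and is untouched.

Step 10
Reactants: 15 C1 ketone; 17 (S)-3-(triisopropylsilyloxy)but-1-yne
Product: 19 1α,5α-diol bearing the 1β-[(3S)-3-(triisopropylsilyloxy)but-1-ynyl] group (C9 ketal), via triethylsilyl ether adduct 18 (not isolated)
Conditions: 17, n-BuLi, THF, −78 °C; CeCl3 (anhydrous), −78 °C; 15, −78 °C; then AcOH/H2O/THF (3:1:1), rt
Reagents that add atoms: none
Why: The weakly basic cerium acetylide should add 1,2 to the hindered, enolisable ketone from the β face, anti to the α-oriented C5 silyloxy group (polar Felkin–Anh model) and to the α C10 methyl, which sets C1 with the hydroxyl α and the carbon chain β; aqueous acetic acid then removes only the triethylsilyl group.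

Step 11
Reactants: 19 1α,5α-diol
Product: 20 1α-hydroxy-5-ketone (C9 ketal)
Conditions: IBX (2-iodoxybenzoic acid), DMSO, rt
Reagents that add atoms: none
Why: IBX oxidises the secondary C5 alcohol of a 1,2-diol to the ketone without glycol cleavage, the tertiary C1 hydroxyl being inert.

Step 12
Reactants: 20 1α-hydroxy-5-ketone (C9 ketal)
Product: 21 1α-hydroxy-5,9-diketone
Conditions: p-TsOH·H2O (cat.), acetone/H2O (10:1), 40 °C
Reagents that add atoms: water, O
Why: Acid-catalysed transketalisation and hydrolysis should free the C9 ketone under conditions mild enough for the triisopropylsilyl ether, the tertiary propargylic alcohol and the C10 centre.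

Step 13
Reactants: 21 1α-hydroxy-5,9-diketone
Product: 22 1α,5β,9β-triol
Conditions: Me4NBH(OAc)3 (excess), MeCN/AcOH (1:1), −20 °C → rt
Reagents that add atoms: none
Why: In this Saksena–Evans reduction the C1 hydroxyl exchanges onto boron and delivers hydride intramolecularly to the α faces of both the α-keto (C5) and the β-keto (C9) groups, so both new carbinols should be β, trans to the C1 hydroxyl (1,2-anti and 1,3-anti), as the target requires.

Step 14
Reactants: 22 1α,5β,9β-triol
Product: 23 9β-tert-butyldimethylsilyl ether (1α,5β-diol)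
Conditions: tBuMe2SiCl, imidazole, DMF, 0 °C → rt
Reagents that add atoms: tert-butyldimethylsilyl chloride, C[Si](C)(Cl)C(C)(C)C
Why: Silylation discriminates by hindrance: the C9 hydroxyl between CH2 and CHMe should react, whereas the C5 hydroxyl between the quaternary C1 and C6 and the tertiary C1 hydroxyl should not.

Step 15
Reactants: 23 9β-silyl ether diol
Product: 24 Mannich base (11-dimethylaminomethyl lactone; CH2NMe2 anti to C8)
Conditions: LiN(iPr)2 (3.5 equiv), THF, −78 → −40 °C; CH2=NMe2+ I− (Eschenmoser's salt), −78 °C → rt; aq. NaHCO3 work-up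
Reagents that add atoms: N,N-dimethylmethyleneiminium iodide, C=[N+](C)C.[I-]
Why: Excess amide base forms the dialkoxide lactone enolate, which is aminomethylated by the iminium salt (Mannich reaction) anti to C8 on the cis-fused lactone; the new C11 centre is lost again in step 18, and N,O-acetals formed at the alkoxides hydrolyse on work-up.

Step 16
Reactants: 24 Mannich base; 25 (2S)-2-methylbutanoic anhydride
Product: 26 5β-[(2S)-2-methylbutanoate] of 24
Conditions: 25 (3 equiv), DMAP, Et3N, CH2Cl2, 40 °C
Reagents that add atoms: none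
Why: DMAP-catalysed acylation of the only remaining secondary hydroxyl with the symmetric anhydride installs the ester without a ketene pathway that could racemise it; the tertiary C1 hydroxyl does not react.

Step 17
Reactants: 26 5β-ester alkyne
Product: 28 C2 ketone (1α-hydroxy-1β-[(3S)-3-(triisopropylsilyloxy)butanoyl]), via Z-alkylidene carbonate 27 (not isolated)
Conditions: AgOAc (10 mol %), DBU (1 equiv), CO2 (1 MPa), toluene, rt; then H2O/THF, rt
Reagents that add atoms: carbon dioxide, O=C=O
Why: The tertiary propargylic alkoxide captures CO2 and the resulting carbonate attacks the silver-activated alkyne in anti 5-exo-dig fashion at C2 (silver-catalysed carboxylative cyclisation), so hydrolysis of carbonate 27 with loss of CO2 puts the ketone oxygen on C2 only; water supplies the two C3 hydrogens and no stereocentre is affected.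

Step 18
Reactants: 28 C2 ketone Mannich base
Product: 30 bis-silyl ether of the target (11(13)-methylene lactone; 9β-OSitBuMe2; 4-OSi(iPr)3), via trimethylammonium iodide 29 (not isolated)
Conditions: MeI (excess), MeOH, rt; then aq. NaHCO3, EtOAc, rt
Reagents that add atoms: none
Why: Exhaustive methylation of the Mannich base and bicarbonate-induced E1cB (Hofmann-type) elimination of trimethylamine unveil the α-methylene lactone under conditions that leave the β-silyloxy ketone and the ester intact.

Step 19
Reactants: 30 bis-silyl ether of the target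
Product: 31 CNP0291806.1, (3aS,5R,6S,7S,8S,8aR)-5,7-dihydroxy-7-[(3S)-3-hydroxybutanoyl]-6-methyl-3-methylidene-2-oxooctahydro-2H-cyclohepta[b]furan-8-yl (2S)-2-methylbutanoate
Conditions: HF·pyridine, pyridine, THF, 0 °C → rt
Reagents that add atoms: none
Why: Fluoride-mediated cleavage of both silyl ethers under buffered acidic conditions avoids base-induced retro-aldol, acyl migration or conjugate addition to the methylene lactone.

**Compound list**

1 | cyclopentane-1,3-dione | O=C1CCC(=O)C1 | starting material
2 | benzyl alcohol | OCc1ccccc1 | starting material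
3 | 3-(benzyloxy)cyclopent-2-en-1-one | O=C1C=C(OCc2ccccc2)CC1 | intermediate
4 | (±)-3-(benzyloxy)-5-methylcyclopent-2-en-1-one | O=C1C=C(OCc2ccccc2)CC1C | intermediate
5 | 2,3-dihydrofuran | C1=COCC1 | starting material
6 | (±)-head-to-tail photoadduct (cis-anti-cis tricycle; C5 benzyl ether; C9 ketone; exo 10-methyl) | O=C1[C@H](C)C[C@]2(OCc3ccccc3)[C@H]1[C@H]1CCO[C@H]12 | intermediate
7 | (±)-cyclobutanol (C5–OH) from 6 | O=C1[C@H](C)C[C@]2(O)[C@H]1[C@H]1CCO[C@H]12 | intermediate
8 | (±)-cis-fused tetrahydrofuran–cycloheptane-1,4-dione, rac-(3aR,6R,8aR)-6-methyl bicyclic 5,8-dione (C5 and C9 ketones; 10α-methyl) | C1CO[C@@H]2[C@H]1CC(=O)[C@H](C)CC2=O | intermediate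
9 | (±)-diketo lactone, rac-(3aS,6R,8aR) (6,12-olide; C5 and C9 ketones; 10α-methyl) | C1C(=O)O[C@@H]2[C@H]1CC(=O)[C@H](C)CC2=O | intermediate
10 | (2R,3R)-butane-2,3-diol | C[C@@H](O)[C@@H](C)O | starting material
11 | C9 (2R,3R)-butane-2,3-diyl ketal of (3aS,6R,8aR)-9 | C1C(=O)O[C@@H]2[C@H]1CC3(O[C@H](C)[C@@H](C)O3)[C@H](C)CC2=O | intermediate
12 | C5 triethylsilyl enol ether (C1=C5) of 11 | C1C(=O)O[C@@H]2[C@H]1CC3(O[C@H](C)[C@@H](C)O3)[C@H](C)C=C2O[Si](CC)(CC)CC | intermediate
13 | C1 alkylborane (1β-BH2; 5α-OSiEt3) | C1C(=O)O[C@@H]2[C@H]1CC3(O[C@H](C)[C@@H](C)O3)[C@H](C)[C@@H](B)[C@@H]2O[Si](CC)(CC)CC | intermediate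
14 | 1β-hydroxy-5α-(triethylsilyloxy) ketal lactone | C1C(=O)O[C@@H]2[C@H]1CC3(O[C@H](C)[C@@H](C)O3)[C@H](C)[C@@H](O)[C@@H]2O[Si](CC)(CC)CC | intermediate
15 | C1 ketone (5α-OSiEt3; C9 ketal) | C1C(=O)O[C@@H]2[C@H]1CC3(O[C@H](C)[C@@H](C)O3)[C@H](C)C(=O)[C@@H]2O[Si](CC)(CC)CC | intermediate
16 | (S)-but-3-yn-2-ol | C#C[C@H](C)O | starting material
17 | (S)-3-(triisopropylsilyloxy)but-1-yne | C#C[C@H](C)O[Si](C(C)C)(C(C)C)C(C)C | intermediate
18 | alkynyl adduct (1α-OH; 1β-alkynyl; 5α-OSiEt3; C9 ketal) | C1C(=O)O[C@@H]2[C@H]1CC3(O[C@H](C)[C@@H](C)O3)[C@H](C)[C@@](O)(C#C[C@H](C)O[Si](C(C)C)(C(C)C)C(C)C)[C@@H]2O[Si](CC)(CC)CC | intermediate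
19 | 1α,5α-diol (1β-alkynyl; C9 ketal) | C1C(=O)O[C@@H]2[C@H]1CC3(O[C@H](C)[C@@H](C)O3)[C@H](C)[C@@](O)(C#C[C@H](C)O[Si](C(C)C)(C(C)C)C(C)C)[C@@H]2O | intermediate
20 | 1α-hydroxy-5-ketone (C9 ketal) | C1C(=O)O[C@@H]2[C@H]1CC3(O[C@H](C)[C@@H](C)O3)[C@H](C)[C@@](O)(C#C[C@H](C)O[Si](C(C)C)(C(C)C)C(C)C)C2=O | intermediate
21 | 1α-hydroxy-5,9-diketone | C1C(=O)O[C@@H]2[C@H]1CC(=O)[C@H](C)[C@@](O)(C#C[C@H](C)O[Si](C(C)C)(C(C)C)C(C)C)C2=O | intermediate
22 | 1α,5β,9β-triol | C1C(=O)O[C@@H]2[C@H]1C[C@@H](O)[C@H](C)[C@@](O)(C#C[C@H](C)O[Si](C(C)C)(C(C)C)C(C)C)[C@H]2O | intermediate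
23 | 9β-tert-butyldimethylsilyl ether (1α,5β-diol) | C1C(=O)O[C@@H]2[C@H]1C[C@@H](O[Si](C)(C)C(C)(C)C)[C@H](C)[C@@](O)(C#C[C@H](C)O[Si](C(C)C)(C(C)C)C(C)C)[C@H]2O | intermediate
24 | Mannich base (11-dimethylaminomethyl lactone; CH2NMe2 anti to C8, expected major epimer) | CN(C)C[C@@H]1C(=O)O[C@@H]2[C@H]1C[C@@H](O[Si](C)(C)C(C)(C)C)[C@H](C)[C@@](O)(C#C[C@H](C)O[Si](C(C)C)(C(C)C)C(C)C)[C@H]2O | intermediate
25 | (2S)-2-methylbutanoic anhydride | CC[C@H](C)C(=O)OC(=O)[C@@H](C)CC | starting material
26 | 5β-[(2S)-2-methylbutanoate] of 24 | CN(C)C[C@@H]1C(=O)O[C@@H]2[C@H]1C[C@@H](O[Si](C)(C)C(C)(C)C)[C@H](C)[C@@](O)(C#C[C@H](C)O[Si](C(C)C)(C(C)C)C(C)C)[C@H]2OC(=O)[C@@H](C)CC | intermediate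
27 | spiro (Z)-alkylidene cyclic carbonate (C1–O–CO–O–C2=C3) | CN(C)C[C@@H]1C(=O)O[C@@H]2[C@H]1C[C@@H](O[Si](C)(C)C(C)(C)C)[C@H](C)[C@]3(OC(=O)O/C3=C\[C@H](C)O[Si](C(C)C)(C(C)C)C(C)C)[C@H]2OC(=O)[C@@H](C)CC | intermediate
28 | C2 ketone (1α-OH; 1β-[(3S)-3-(triisopropylsilyloxy)butanoyl]) | CN(C)C[C@@H]1C(=O)O[C@@H]2[C@H]1C[C@@H](O[Si](C)(C)C(C)(C)C)[C@H](C)[C@@](O)(C(=O)C[C@H](C)O[Si](C(C)C)(C(C)C)C(C)C)[C@H]2OC(=O)[C@@H](C)CC | intermediate
29 | trimethylammonium iodide of 28 | C[N+](C)(C)C[C@@H]1C(=O)O[C@@H]2[C@H]1C[C@@H](O[Si](C)(C)C(C)(C)C)[C@H](C)[C@@](O)(C(=O)C[C@H](C)O[Si](C(C)C)(C(C)C)C(C)C)[C@H]2OC(=O)[C@@H](C)CC.[I-] | intermediate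
30 | bis-silyl ether of the target (11(13)-methylene lactone) | C=C1C(=O)O[C@@H]2[C@H]1C[C@@H](O[Si](C)(C)C(C)(C)C)[C@H](C)[C@@](O)(C(=O)C[C@H](C)O[Si](C(C)C)(C(C)C)C(C)C)[C@H]2OC(=O)[C@@H](C)CC | intermediate
31 | CNP0291806.1 (1α,9β-dihydroxy; 5β-(2S)-2-methylbutanoyloxy; 10α-methyl; 1β-(3S)-3-hydroxybutanoyl) | C=C1C(=O)O[C@@H]2[C@H]1C[C@@H](O)[C@H](C)[C@@](O)(C(=O)C[C@H](C)O)[C@H]2OC(=O)[C@@H](C)CC | target

**Totals**

Total step count: 19. Longest linear sequence: 18 steps (steps 1–8 and 10–19, from cyclopentane-1,3-dione); step 9 is a one-step side branch.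

**Steps most likely to fail, with fallbacks**

Step 3. The electron-rich vinylogous ester may add sluggishly or with competing head-to-head orientation, the benzyl group may divert the excited state, and hydrogenolysis of the hindered tertiary benzyl ether may stall so that the cyclobutane is never opened. The fallback replaces reductive unmasking by an acid-triggered push–pull fragmentation and sets out from 1. Compound 1 is condensed with methanol (HC(OMe)3, p-TsOH) to 3-methoxycyclopent-2-en-1-one F1. Kinetic methylation as in step 2 gives (±)-3-methoxy-5-methylcyclopent-2-en-1-one F2. Irradiation with 5 as in step 3 gives the methoxy photoadduct F3. Aqueous HCl in THF then protonates the C9 carbonyl, the methoxy lone pair pushes the C5–C8 bond open, and hydrolysis of the resulting oxocarbenium ion brings the material back to the route at 8. This answers the unmasking and benzyl-related failures; it does not by itself correct a poor head-to-tail preference.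

Step 17. Carboxylation of the hindered tertiary alkoxide may not proceed, and the stoichiometric amidine base may cause β-elimination of the silyloxy group from the new ketone or acyl migration from C5. The fallback forms the carbonate beforehand and cyclises it under neutral conditions; it sets out from 26. Deprotonation with KN(SiMe3)2 at −78 °C and trapping with Boc2O should give the tert-butyl carbonate F4. With the dimethylamino group buffered by one equivalent of camphorsulfonic acid, Ph3PAuNTf2 (cat.) in CH2Cl2 should induce 5-exo-dig attack of the carbonate carbonyl on C2 with loss of isobutene. This comes back to the route at 27, which is hydrolysed to 28 as in step 17.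

Step 5. The two diastereomeric ketals may not be discriminated well enough by chromatography, and acid may epimerise C10 during ketalisation. The fallback resolves by enzymatic kinetic resolution instead and sets out from 9. Racemic 9 is exposed to a ketoreductase (NADPH, isopropanol, buffer) selected to reduce the activated C5 carbonyl of the (3aR,6S,8aS) enantiomer only. The resulting alcohol F5 of the unwanted enantiomer is separated, and the recovered (3aS,6R,8aR) enantiomer comes back to the route at 9, from which step 5 should give 11 as a single diastereomer.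

**Further compounds**

F1 | step 3 | 3-methoxycyclopent-2-en-1-one | COC1=CC(=O)CC1
F2 | step 3 | (±)-3-methoxy-5-methylcyclopent-2-en-1-one | COC1=CC(=O)C(C)C1
F3 | step 3 | (±)-methoxy photoadduct (C5 methyl ether analogue of 6) | O=C1[C@H](C)C[C@]2(OC)[C@H]1[C@H]1CCO[C@H]12
F4 | step 17 | tert-butyl carbonate of 26 (at the C1 oxygen) | CN(C)C[C@@H]1C(=O)O[C@@H]2[C@H]1C[C@@H](O[Si](C)(C)C(C)(C)C)[C@H](C)[C@@](OC(=O)OC(C)(C)C)(C#C[C@H](C)O[Si](C(C)C)(C(C)C)C(C)C)[C@H]2OC(=O)[C@@H](C)CC
F5 | step 5 | C5 alcohol of the (3aR,6S,8aS) enantiomer of 9 (carbinol configuration set by the enzyme, left open) | C1C(=O)O[C@H]2[C@@H]1CC(=O)[C@@H](C)CC2O
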